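**Retrosynthetic overview**
1. The free phenol is released last by fluoride desilylation. The angelate comes from acylating the (S)-carbinol with a preformed angelic mixed anhydride, so the Z geometry is bought rather than made.
2. The prenyl terminus comes from cross metathesis of an (S)-homoallylic alcohol with 2-methyl-2-butene.
3. Key C–C bond (carbinol carbon to CH2): Brown asymmetric carbonyl allylation of a 2-arylacrolein with the allylborane derived from (+)-α-pinene. This sets the only stereocentre.
4. The 2-arylacrolein comes from Mannich methylenation of an arylacetaldehyde, itself made by Wittig homologation of a protected salicylaldehyde.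
5. The salicylaldehyde comes from 2,6-dimethoxytoluene (Vilsmeier, Baeyer–Villiger, Mg-directed ortho-formylation). No ring is formed, because the benzene ring is bought.

**Assumption:** the SMILES is read as the (S)-carbinol esterified with (Z)-2-methylbut-2-enoic (angelic) acid.
**Abbreviations:** Ar = 3,5-dimethoxy-4-methyl-2-(triisopropylsilyloxy)phenyl; TIPS = Si(i-Pr)3; Ipc = isopinocampheyl derived from (+)-α-pinene.

**Step 1**
Reactants: 1 2,6-dimethoxytoluene
Product: 3 2,4-dimethoxy-3-methylbenzaldehyde, via iminium chloride 2 (not isolated)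
Conditions: POCl3 (1.5 equiv), DMF, 0 → 90 °C, 4 h; then ice-water, rt
Reagents that add atoms: N,N-dimethylformamide CN(C)C=O; water O
Why: Vilsmeier–Haack formylation attacks the only position that is ortho to one methoxy group and para to the other (C3 and C5 are equivalent by symmetry), and water hydrolyses 2 to the aldehyde.

**Step 2**
Reactants: 3 2,4-dimethoxy-3-methylbenzaldehyde
Product: 5 2,4-dimethoxy-3-methylphenol, via aryl formate 4 (not isolated)
Conditions: mCPBA (1.3 equiv), CH2Cl2, 0 °C → rt; aq. NaHCO3 wash; crude 4, K2CO3 (0.2 equiv), MeOH, rt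
Reagents that add atoms: mCPBA O=C(OO)c1cccc(Cl)c1
Why: In this Baeyer–Villiger (Dakin-type) oxidation the electron-rich aryl group migrates to oxygen in preference to hydride, and the labile formate 4 is cleaved by base-catalysed transesterification with methanol.

**Step 3**
Reactants: 5 2,4-dimethoxy-3-methylphenol
Product: 7 2-hydroxy-3,5-dimethoxy-4-methylbenzaldehyde, via salicyl alcohol 6 (not isolated)
Conditions: MgCl2 (2 equiv), Et3N (4 equiv), (CH2O)n (6 equiv), MeCN, reflux, 6 h; 1 M HCl work-up
Reagents that add atoms: paraformaldehyde (as formaldehyde) C=O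
Why: In the Casnati–Skattebøl ortho-formylation Mg2+ ties formaldehyde to the phenol oxygen, so the new bond forms only at the one free ortho carbon and not at the position activated by the methoxy groups, and a second formaldehyde then oxidises 6 by Oppenauer-type hydride transfer.

**Step 4**
Reactants: 7 2-hydroxy-3,5-dimethoxy-4-methylbenzaldehyde
Product: 8 3,5-dimethoxy-4-methyl-2-(triisopropylsilyloxy)benzaldehyde (ArCHO)
Conditions: TIPSCl (1.3 equiv), imidazole (2.5 equiv), DMF, rt → 40 °C
Reagents that add atoms: chlorotriisopropylsilane CC(C)[Si](Cl)(C(C)C)C(C)C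
Why: Imidazole-promoted silylation gives a TIPS ether that withstands ylide, dilute aqueous acid, amine base, perborate and 80 °C, resists O-to-O migration, and can be removed at the end with buffered fluoride.

**Step 5**
Reactants: 8 ArCHO
Product: 9 1-(2-methoxyethenyl)-3,5-dimethoxy-4-methyl-2-(triisopropylsilyloxy)benzene (ArCH=CHOMe as an E/Z mixture)
Conditions: MeOCH2PPh3Cl (1.5 equiv), NaN(SiMe3)2 (1.45 equiv), THF, 0 °C; then 8, 0 °C → rt
Reagents that add atoms: (methoxymethyl)triphenylphosphonium chloride COC[P+](c1ccccc1)(c1ccccc1)c1ccccc1.[Cl-]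
Why: This Wittig one-carbon homologation runs in aprotic medium with the base kept below the phosphonium salt so the silyl ether is untouched, and the E/Z ratio is irrelevant because both isomers hydrolyse to the same aldehyde.

**Step 6**
Reactants: 9 ArCH=CHOMe
Product: 10 2-[3,5-dimethoxy-4-methyl-2-(triisopropylsilyloxy)phenyl]acetaldehyde (ArCH2CHO)
Conditions: 3 M aq. HCl (cat.), THF, 40 °C, 3 h; used crude
Reagents that add atoms: water O
Why: Acid-catalysed enol ether hydrolysis (C-protonation, addition of water, loss of methanol) proceeds under conditions to which a phenolic TIPS ether is inert.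

**Step 7**
Reactants: 10 ArCH2CHO
Product: 12 2-[3,5-dimethoxy-4-methyl-2-(triisopropylsilyloxy)phenyl]prop-2-enal (2-arylacrolein), via Mannich base 11 (not isolated)
Conditions: (CH2=NMe2)I (1.5 equiv), Et3N (2 equiv), CH2Cl2, rt, 12 h; pH 4 buffer wash, short silica plug, used at once
Reagents that add atoms: Eschenmoser's salt C=[N+](C)C.[I-]
Why: The readily enolised arylacetaldehyde undergoes a Mannich reaction with the preformed iminium salt, and E1cB loss of dimethylamine from 11 (α-methylenation) gives an enal that the twisted ortho-substituted aryl group protects from dimerisation.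

**Step 8**
Reactants: 13 (−)-B-methoxydiisopinocampheylborane; 14 allylmagnesium bromide (1 M in Et2O, 0.95 equiv)
Product: 15 B-allyldiisopinocampheylborane (Ipc groups from (+)-α-pinene), used as a filtered solution
Conditions: Et2O, 0 °C → rt, 1 h; pentane, filtration under argon
Reagents that add atoms: none
Why: The Grignard reagent displaces methoxide at boron, and removing the precipitated magnesium salts gives the salt-free Brown reagent that still reacts fast at −100 °C.

**Step 9**
Reactants: 12 2-arylacrolein; 15 B-allyldiisopinocampheylborane (1.3 equiv)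
Product: 17 (3S)-2-Ar-hexa-1,5-dien-3-ol, via borinate ester 16 (not isolated)
Conditions: Et2O/pentane, −100 °C, 2 h; then NaBO3·4H2O, THF/H2O, rt
Reagents that add atoms: none
Why: Brown asymmetric carbonyl allylation is a strictly 1,2-selective addition through a closed Zimmerman–Traxler chair in which the (+)-α-pinene-derived Ipc groups direct allyl to the Si face of the aldehyde (the sense that turns benzaldehyde into (S)-1-phenylbut-3-en-1-ol), which sets the (S)-centre, and mild perborate cleaves the boron residues without touching the silyl ether.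

**Step 10**
Reactants: 17 (3S)-2-Ar-hexa-1,5-dien-3-ol
Product: 18 (3S)-2-Ar-6-methylhepta-1,5-dien-3-ol
Conditions: second-generation Grubbs catalyst RuCl2(=CHPh)(PCy3)(SIMes) (5 mol%), 2-methyl-2-butene/CH2Cl2 1:1, 40 °C, sealed tube, 12 h
Reagents that add atoms: 2-methyl-2-butene CC=C(C)C
Why: Olefin cross metathesis engages only the monosubstituted terminal alkene, because the 1,1-disubstituted alkene is blocked by the ortho-substituted aryl group and the carbinol, ring closure would need a cyclobutene, and the stereocentre is not involved.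

**Step 11**
Reactants: 19 angelic acid [(Z)-2-methylbut-2-enoic acid]
Product: 20 angelic 2,4,6-trichlorobenzoic anhydride (filtered toluene solution)
Conditions: 2,4,6-Cl3C6H2COCl (1.0 equiv), Et3N (1.0 equiv), toluene, rt, 2 h; filter
Reagents that add atoms: 2,4,6-trichlorobenzoyl chloride O=C(Cl)c1c(Cl)cc(Cl)cc1Cl
Why: Mixed-anhydride formation with the Yamaguchi reagent activates the acid at room temperature without excess base or a nucleophilic catalyst, so the Z-alkene is not isomerised.

**Step 12**
Reactants: 18 (3S)-2-Ar-6-methylhepta-1,5-dien-3-ol; 20 angelic 2,4,6-trichlorobenzoic anhydride (3 equiv)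
Product: 21 (3S)-2-Ar-6-methylhepta-1,5-dien-3-yl (2Z)-2-methylbut-2-enoate
Conditions: toluene, 80 °C, 24 h, no DMAP; aq. NaHCO3 work-up
Reagents that add atoms: none
Why: In this Yamaguchi-type esterification without nucleophilic catalyst the alcohol attacks the unhindered angeloyl carbonyl, which avoids both the Michael-type Z-to-E isomerisation caused by DMAP and any alkoxide that could trigger silyl migration or anionic oxy-Cope rearrangement, and the C–O bond at C3 stays intact so the configuration is retained.

**Step 13**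
Reactants: 21 (3S)-2-Ar-6-methylhepta-1,5-dien-3-yl (2Z)-2-methylbut-2-enoate
Product: 22 (3S)-2-(2-hydroxy-3,5-dimethoxy-4-methylphenyl)-6-methylhepta-1,5-dien-3-yl (2Z)-2-methylbut-2-enoate (target)
Conditions: Bu4NF (1.2 equiv), AcOH (1.3 equiv), THF, 0 °C, 30 min
Reagents that add atoms: none
Why: Fluoride-mediated desilylation cleaves aryl silyl ethers within minutes, and the acetic acid buffer protonates the phenol as it forms, so the allylic angelate, its Z geometry and the stereocentre are left untouched.

**Compound list**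
1 | 2,6-dimethoxytoluene | COc1cccc(OC)c1C | starting material
2 | N-[(2,4-dimethoxy-3-methylphenyl)methylidene]-N-methylmethanaminium chloride | C[N+](C)=Cc1ccc(OC)c(C)c1OC.[Cl-] | intermediate
3 | 2,4-dimethoxy-3-methylbenzaldehyde | COc1ccc(C=O)c(OC)c1C | intermediate
4 | 2,4-dimethoxy-3-methylphenyl formate | COc1ccc(OC=O)c(OC)c1C | intermediate
5 | 2,4-dimethoxy-3-methylphenol | COc1ccc(O)c(OC)c1C | intermediate
6 | 2-(hydroxymethyl)-4,6-dimethoxy-5-methylphenol (present as its magnesium salt) | COc1cc(CO)c(O)c(OC)c1C | intermediate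
7 | 2-hydroxy-3,5-dimethoxy-4-methylbenzaldehyde | COc1cc(C=O)c(O)c(OC)c1C | intermediate
8 | 3,5-dimethoxy-4-methyl-2-(triisopropylsilyloxy)benzaldehyde | COc1cc(C=O)c(O[Si](C(C)C)(C(C)C)C(C)C)c(OC)c1C | intermediate
9 | 1-(2-methoxyethenyl)-3,5-dimethoxy-4-methyl-2-(triisopropylsilyloxy)benzene, E/Z mixture | COC=Cc1cc(OC)c(C)c(OC)c1O[Si](C(C)C)(C(C)C)C(C)C | intermediate
10 | 2-[3,5-dimethoxy-4-methyl-2-(triisopropylsilyloxy)phenyl]acetaldehyde | O=CCc1cc(OC)c(C)c(OC)c1O[Si](C(C)C)(C(C)C)C(C)C | intermediate
11 | 3-(dimethylamino)-2-[3,5-dimethoxy-4-methyl-2-(triisopropylsilyloxy)phenyl]propanal (racemic) | CN(C)CC(C=O)c1cc(OC)c(C)c(OC)c1O[Si](C(C)C)(C(C)C)C(C)C | intermediate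
12 | 2-[3,5-dimethoxy-4-methyl-2-(triisopropylsilyloxy)phenyl]prop-2-enal | C=C(C=O)c1cc(OC)c(C)c(OC)c1O[Si](C(C)C)(C(C)C)C(C)C | intermediate
13 | (−)-B-methoxydiisopinocampheylborane (from (+)-α-pinene) | COB([C@@H]1C[C@@H]2C[C@H]([C@H]1C)C2(C)C)[C@@H]1C[C@@H]2C[C@H]([C@H]1C)C2(C)C | starting material
14 | allylmagnesium bromide | C=CC[Mg]Br | starting material
15 | B-allyldiisopinocampheylborane (Ipc from (+)-α-pinene) | C=CCB([C@@H]1C[C@@H]2C[C@H]([C@H]1C)C2(C)C)[C@@H]1C[C@@H]2C[C@H]([C@H]1C)C2(C)C | intermediate
16 | (3S)-2-[3,5-dimethoxy-4-methyl-2-(triisopropylsilyloxy)phenyl]hexa-1,5-dien-3-yl diisopinocampheylborinate | C=C(c1cc(OC)c(C)c(OC)c1O[Si](C(C)C)(C(C)C)C(C)C)[C@H](CC=C)OB([C@@H]1C[C@@H]2C[C@H]([C@H]1C)C2(C)C)[C@@H]1C[C@@H]2C[C@H]([C@H]1C)C2(C)C | intermediate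
17 | (3S)-2-[3,5-dimethoxy-4-methyl-2-(triisopropylsilyloxy)phenyl]hexa-1,5-dien-3-ol | C=C(c1cc(OC)c(C)c(OC)c1O[Si](C(C)C)(C(C)C)C(C)C)[C@H](CC=C)O | intermediate
18 | (3S)-2-[3,5-dimethoxy-4-methyl-2-(triisopropylsilyloxy)phenyl]-6-methylhepta-1,5-dien-3-ol | C=C(c1cc(OC)c(C)c(OC)c1O[Si](C(C)C)(C(C)C)C(C)C)[C@H](CC=C(C)C)O | intermediate
19 | angelic acid, (Z)-2-methylbut-2-enoic acid | C/C=C(/C)C(=O)O | starting material
20 | (Z)-2-methylbut-2-enoic 2,4,6-trichlorobenzoic anhydride | C/C=C(/C)C(=O)OC(=O)c1c(Cl)cc(Cl)cc1Cl | intermediate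
21 | (3S)-2-[3,5-dimethoxy-4-methyl-2-(triisopropylsilyloxy)phenyl]-6-methylhepta-1,5-dien-3-yl (2Z)-2-methylbut-2-enoate | C=C(c1cc(OC)c(C)c(OC)c1O[Si](C(C)C)(C(C)C)C(C)C)[C@H](CC=C(C)C)OC(=O)/C(C)=C\C | intermediate
22 | (3S)-2-(2-hydroxy-3,5-dimethoxy-4-methylphenyl)-6-methylhepta-1,5-dien-3-yl (2Z)-2-methylbut-2-enoate | C=C(c1cc(OC)c(C)c(OC)c1O)[C@H](CC=C(C)C)OC(=O)/C(C)=C\C | target

**Total step count:** 13.
**Longest linear sequence:** 11 steps (steps 1–7, 9, 10, 12, 13, from 2,6-dimethoxytoluene). Steps 8 and 11 are one-step side branches.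

**Three steps most likely to fail**

**Step 12 (angeloylation).** The risks are slow acylation of the hindered carbinol and drift of the angelate to the tiglate.
- The fallback builds the Z-alkene on the ester instead of importing it, and sets out from 18.
- Coupling with 2-[bis(2,2,2-trifluoroethoxy)phosphoryl]propanoic acid (EDC·HCl, DMAP, CH2Cl2, rt) is safe here because no Z-alkene is present yet. It gives the phosphonopropanoate ester F1.
- Still–Gennari olefination of F1 (KN(SiMe3)2, 18-crown-6, THF, −78 °C, then acetaldehyde) forms the Z-trisubstituted enoate under kinetic control and comes back to the route at 21.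

**Step 9 (asymmetric allylation).** The risks are insufficient ee with the bulky α-aryl enal and loss of the labile enal.
- The fallback keeps the same bond construction but sets the configuration by resolution, and sets out from 12.
- Direct addition of 14 (Et2O, −78 °C) gives the racemic dienol F2.
- Sharpless kinetic resolution follows (Ti(OiPr)4, D-(−)-diisopropyl tartrate, t-BuOOH 0.6 equiv, 4 Å molecular sieves, CH2Cl2, −20 °C).
- The fast-reacting (R)-enantiomer is epoxidised at its allylic alkene to the erythro epoxy alcohol F3. The (S)-enantiomer is left behind and, after chromatography, comes back to the route at 17.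

**Step 7 (Mannich methylenation).** The risks are re-addition of the liberated amine to the enal and oligomerisation.
- The fallback reaches the enal through the acrylate oxidation level and a neutral final oxidation, and sets out from 10.
- Pinnick oxidation (NaClO2, NaH2PO4, 2-methyl-2-butene, t-BuOH/H2O) gives the arylacetic acid F4.
- Me3SiCHN2 (toluene/MeOH) gives the methyl arylacetate F5.
- Aldol-type hydroxymethylation and dehydration ((CH2O)n, K2CO3, Bu4NBr, toluene, 80 °C) gives the methyl 2-arylacrylate F6.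
- i-Bu2AlH (CH2Cl2, −78 °C) gives the 2-arylallyl alcohol F7.
- MnO2 (CH2Cl2, rt) comes back to the route at 12 in an amine-free medium, ready for immediate allylation.

**Further compounds**
F1 | step 12 | (3S)-2-[3,5-dimethoxy-4-methyl-2-(triisopropylsilyloxy)phenyl]-6-methylhepta-1,5-dien-3-yl 2-[bis(2,2,2-trifluoroethoxy)phosphoryl]propanoate (epimers at the phosphonate carbon) | C=C(c1cc(OC)c(C)c(OC)c1O[Si](C(C)C)(C(C)C)C(C)C)[C@H](CC=C(C)C)OC(=O)C(C)P(=O)(OCC(F)(F)F)OCC(F)(F)F
F2 | step 9 | racemic 2-[3,5-dimethoxy-4-methyl-2-(triisopropylsilyloxy)phenyl]hexa-1,5-dien-3-ol | C=C(c1cc(OC)c(C)c(OC)c1O[Si](C(C)C)(C(C)C)C(C)C)C(CC=C)O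
F3 | step 9 | (1R)-1-{(2S)-2-[3,5-dimethoxy-4-methyl-2-(triisopropylsilyloxy)phenyl]oxiran-2-yl}but-3-en-1-ol | C=CC[C@@H](O)[C@]1(c2cc(OC)c(C)c(OC)c2O[Si](C(C)C)(C(C)C)C(C)C)CO1
F4 | step 7 | 2-[3,5-dimethoxy-4-methyl-2-(triisopropylsilyloxy)phenyl]acetic acid | OC(=O)Cc1cc(OC)c(C)c(OC)c1O[Si](C(C)C)(C(C)C)C(C)C
F5 | step 7 | methyl 2-[3,5-dimethoxy-4-methyl-2-(triisopropylsilyloxy)phenyl]acetate | COC(=O)Cc1cc(OC)c(C)c(OC)c1O[Si](C(C)C)(C(C)C)C(C)C
F6 | step 7 | methyl 2-[3,5-dimethoxy-4-methyl-2-(triisopropylsilyloxy)phenyl]prop-2-enoate | C=C(C(=O)OC)c1cc(OC)c(C)c(OC)c1O[Si](C(C)C)(C(C)C)C(C)C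
F7 | step 7 | 2-[3,5-dimethoxy-4-methyl-2-(triisopropylsilyloxy)phenyl]prop-2-en-1-ol | C=C(CO)c1cc(OC)c(C)c(OC)c1O[Si](C(C)C)(C(C)C)C(C)C
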